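**Retrosynthetic overview**
1. Endgame: the C15 acid comes from the C15 allylic alcohol, the 6β-hydroxyl from α-face hydride addition to a labd-8-en-6-one, and that ketone by deconjugation of an 8-methyl-7-en-6-one made from a ring B 6,8-dione (O8 triflation, methyl coupling).
2. Feature used: in ring B the carbinol carbon C6 and the methyl-bearing alkene carbon C8 are 1,3-related through C7, so ring B is a masked cyclohexane-1,3-dione; it is closed by a Claisen condensation joining C7 (methyl of a C5 acetyl group) to C8 (ester carbon on C9).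
3. The keto ester comes from an Ireland–Claisen rearrangement of a (6R)-allylic ester, which sets quaternary C10 and the C9 ester branch; the C5 ethylidene it leaves is converted to the acetyl group by hydroboration and oxidation.
4. Borane would also attack a C13=C14 alkene, so the C9 branch is carried through that stage as a 2-(benzyloxy)ethyl stub (C11–C12) and completed at C12–C13 by Negishi coupling with an (E)-alkenyl iodide before ring closure.
5. Ring order: ring A is the starting 2-methylcyclohexane-1,3-dione (C19 by hydroxymethylation, C3/C4 by ketoreductase desymmetrisation); ring B is formed second, in step 18.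

Key step: step 18

Remark: a commercial ketoreductase panel is assumed to contain an enzyme with the (2S,3R) selectivity needed in step 3.
Conventions: labdane numbering throughout; β is the face of the C10 methyl; TBS = tert-butyldimethylsilyl; Bn = benzyl. After step 10 the C9 centre, and after step 12 the C5 centre, are carried as epimer mixtures; both are α to carbonyl groups and are settled or erased in steps 18 and 21.

**Step 1**
Reactants: 1 2-methylcyclohexane-1,3-dione
Product: 2 2-(hydroxymethyl)-2-methylcyclohexane-1,3-dione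
Conditions: 37% aq. HCHO, NaHCO3 (cat.), THF/H2O, rt
Reagents that add atoms: formaldehyde (C=O)
Why: Aldol-type hydroxymethylation of the doubly stabilised dione enolate at C2 (future C4) gives the achiral quaternary dione carrying the future C19.

**Step 2**
Reactants: 2 2-(hydroxymethyl)-2-methylcyclohexane-1,3-dione
Product: 3 2-[(TBS-oxy)methyl]-2-methylcyclohexane-1,3-dione
Conditions: TBSCl, imidazole, DMF, 0 °C to rt
Reagents that add atoms: tert-butyldimethylsilyl chloride (CC(C)(C)[Si](C)(C)Cl)
Why: Standard silylation of the primary alcohol, which also blocks retro-aldol loss of formaldehyde in later steps.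

**Step 3**
Reactants: 3 2-[(TBS-oxy)methyl]-2-methylcyclohexane-1,3-dione
Product: 4 (2S,3R)-2-[(TBS-oxy)methyl]-3-hydroxy-2-methylcyclohexan-1-one
Conditions: ketoreductase (anti-Prelog, chosen from a commercial screening panel), NADP+ (cat.), i-PrOH, pH 7 phosphate buffer/DMSO, 30 °C
Reagents that add atoms: none
Why: Enzymatic desymmetrisation of a prochiral 2,2-disubstituted cyclohexane-1,3-dione: reduction of one enantiotopic carbonyl from one face sets C3 (R, hydroxyl cis to the methyl) and the quaternary C4 (S) together under enzyme control.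

**Step 4**
Reactants: 4 (2S,3R)-2-[(TBS-oxy)methyl]-3-hydroxy-2-methylcyclohexan-1-one
Product: 5 (2S,3R)-3-(TBS-oxy)-2-[(TBS-oxy)methyl]-2-methylcyclohexan-1-one
Conditions: TBSOTf, 2,6-lutidine, CH2Cl2, −78 to 0 °C
Reagents that add atoms: tert-butyldimethylsilyl triflate (CC(C)(C)[Si](C)(C)OS(=O)(=O)C(F)(F)F)
Why: Silyl triflate silylation of the hindered secondary alcohol next to the quaternary carbon, under non-nucleophilic base so that the β-hydroxy ketone does not undergo retro-aldol cleavage.

**Step 5**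
Reactants: 5 (2S,3R)-3-(TBS-oxy)-2-[(TBS-oxy)methyl]-2-methylcyclohexan-1-one
Product: 7 (2S,3R)-3-(TBS-oxy)-2-[(TBS-oxy)methyl]-2,6-dimethylcyclohexan-1-one (both C6 epimers), via lithium enolate 6 (not isolated)
Conditions: LDA, THF, −78 °C; MeI, −78 to 0 °C
Reagents that add atoms: iodomethane (CI)
Why: Enolate alkylation at the only enolisable α-carbon (the other is quaternary) installs the future C10 methyl; its configuration is irrelevant because this carbon becomes sp2 in the next step.

**Step 6**
Reactants: 7 (2S,3R)-3-(TBS-oxy)-2-[(TBS-oxy)methyl]-2,6-dimethylcyclohexan-1-one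
Product: 9 (5R,6S)-5-(TBS-oxy)-6-[(TBS-oxy)methyl]-2,6-dimethylcyclohex-1-en-1-yl triflate, via potassium enolate 8 (not isolated)
Conditions: KHMDS, THF, −78 °C; PhNTf2, −78 °C to rt
Reagents that add atoms: N-phenylbis(trifluoromethanesulfonimide) (O=S(=O)(N(c1ccccc1)S(=O)(=O)C(F)(F)F)C(F)(F)F)
Why: Enol triflate formation; the single possible enolate gives the tetrasubstituted C5=C10 enol triflate.

**Step 7**
Reactants: 9 (5R,6S)-5-(TBS-oxy)-6-[(TBS-oxy)methyl]-2,6-dimethylcyclohex-1-en-1-yl triflate; 10 tributyl(1-ethoxyvinyl)stannane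
Product: 12 1-[(5R,6S)-5-(TBS-oxy)-6-[(TBS-oxy)methyl]-2,6-dimethylcyclohex-1-en-1-yl]ethan-1-one, via 1-ethoxyvinyl diene 11 (not isolated)
Conditions: Pd(PPh3)4 (cat.), LiCl, dioxane, 90 °C; then 1 M HCl, THF, 0 °C
Reagents that add atoms: water (O)
Why: Stille coupling of the enol triflate with the acetyl-anion equivalent, then mild hydrolysis of the enol ether, gives the C5 acetyl enone (C6, C7) without touching the silyl ethers.

**Step 8**
Reactants: 12 1-[(5R,6S)-5-(TBS-oxy)-6-[(TBS-oxy)methyl]-2,6-dimethylcyclohex-1-en-1-yl]ethan-1-one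
Product: 13 (1R)-1-[(5R,6S)-5-(TBS-oxy)-6-[(TBS-oxy)methyl]-2,6-dimethylcyclohex-1-en-1-yl]ethan-1-ol
Conditions: (S)-2-methyl-CBS-oxazaborolidine (C18H20BNO, cat.), BH3·SMe2, THF, −30 °C; MeOH quench
Reagents that add atoms: none
Why: Corey–Bakshi–Shibata reduction: the tetrasubstituted alkenyl group is the large and the methyl the small substituent, so the (S)-catalyst should give the (6R)-carbinol under reagent control.

**Step 9**
Reactants: 13 (1R)-allylic alcohol; 14 4-(benzyloxy)butanoic acid
Product: 15 (1R)-1-[(5R,6S)-5-(TBS-oxy)-6-[(TBS-oxy)methyl]-2,6-dimethylcyclohex-1-en-1-yl]ethyl 4-(benzyloxy)butanoate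
Conditions: DCC, 4-(dimethylamino)pyridine (cat.), CH2Cl2, 0 °C to rt
Reagents that add atoms: none
Why: Steglich esterification attaches C8, C9, C11 and C12 to the C6 oxygen without disturbing the carbinol centre.

**Step 10**
Reactants: 15 allylic 4-(benzyloxy)butanoate
Product: 18 ethylidene acid (ring A with (Z)-C5=CH–CH3; C10 bearing β-methyl and α-CH(CO2H)CH2CH2OBn; 3α-OTBS; 19-OTBS; C9 epimers), via silyl ketene acetal 16 (not isolated), via trimethylsilyl ester 17 (not isolated)
Conditions: LDA, TMSCl/Et3N, THF, −78 °C, then 65 °C; 1 M aq. HCl work-up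
Reagents that add atoms: none
Why: Ireland–Claisen rearrangement: in the [3,3] transition state H6 points toward the C10 methyl and the C7 methyl away from it (A(1,3) strain), so the C6–O bond of the (6R)-ester lies on the α face and C9 bonds to C10 from that face, setting quaternary C10 with its methyl β, while C9 forms as an epimer mixture that does not matter.

**Step 11**
Reactants: 18 ethylidene acid
Product: 19 methyl ester of 18
Conditions: MeI, K2CO3, DMF, rt
Reagents that add atoms: iodomethane (CI)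
Why: SN2 O-alkylation of the carboxylate gives the methyl ester needed as the Claisen electrophile and protects the acid from borane.

**Step 12**
Reactants: 19 ethylidene methyl ester
Product: 21 C6 alcohol (ring A with C5–CH(OH)CH3; diastereomers at C5 and C6 and C9), via C6 alkylborane 20 (not isolated)
Conditions: BH3·SMe2, THF, 0 °C to rt; then 30% H2O2, aq. NaOAc, 0 °C to rt
Reagents that add atoms: hydrogen peroxide (OO)
Why: Hydroboration–oxidation puts boron on the less substituted C6 and hydrogen on C5 of the exocyclic alkene, which is clean only because the branch has no C13=C14 alkene yet; the buffered oxidation limits lactonisation of the δ-hydroxy ester, and the new C5 and C6 centres are later equilibrated or oxidised away.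

**Step 13**
Reactants: 21 C6 alcohol
Product: 22 methyl 12-(benzyloxy) keto ester (ring A with C5 acetyl; C10 carrying CH(CO2Me)CH2CH2OBn; C5 and C9 epimers)
Conditions: Dess–Martin periodinane, CH2Cl2, 0 °C to rt
Reagents that add atoms: none
Why: Dess–Martin oxidation of the hindered secondary alcohol gives the C5 acetyl group under neutral conditions that do not trigger premature Claisen closure.

**Step 14**
Reactants: 22 methyl 12-(benzyloxy) keto ester
Product: 24 12-iodo keto ester, via 12-hydroxy keto ester 23 (not isolated)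
Conditions: H2 (1 atm), 10% Pd on carbon, EtOAc, rt; filter; then I2, PPh3, imidazole, CH2Cl2, 0 °C
Reagents that add atoms: iodine (II)
Why: Hydrogenolysis of the benzyl ether (no alkene is present) followed directly by Appel-type iodination of the primary alcohol, telescoped so that the γ-hydroxy ester is converted before it can lactonise.

**Step 15**
Reactants: 25 but-2-yn-1-ol
Product: 26 tert-butyl(but-2-yn-1-yloxy)dimethylsilane
Conditions: TBSCl, imidazole, CH2Cl2, rt
Reagents that add atoms: tert-butyldimethylsilyl chloride (CC(C)(C)[Si](C)(C)Cl)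
Why: Standard silylation of the propargylic alcohol (future C15 oxygen).

**Step 16**
Reactants: 26 tert-butyl(but-2-yn-1-yloxy)dimethylsilane
Product: 28 (E)-tert-butyl[(3-iodobut-2-en-1-yl)oxy]dimethylsilane, via alkenylzirconocene chloride 27 (not isolated)
Conditions: Cp2Zr(H)Cl, THF, rt to 40 °C; then I2, 0 °C
Reagents that add atoms: iodine (II)
Why: Hydrozirconation adds Zr–H syn with zirconium at the less hindered methyl-bearing alkyne carbon, and iodinolysis with retention gives the (E)-alkenyl iodide (C13–C16 unit); any 2-iodo regioisomer is removed by chromatography.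

**Step 17**
Reactants: 24 12-iodo keto ester; 28 (E)-alkenyl iodide
Product: 30 methyl 3α,15,19-tris(TBS-oxy)-6-oxo-7,8-seco-17-norlabd-13E-en-8-oate (ring A keto ester with complete side chain; C5 and C9 epimers), via alkylzinc iodide 29 (not isolated)
Conditions: Zn dust (activated), LiCl, THF, 35 °C; then 28, Pd(PPh3)4 (cat.), THF, rt to 45 °C
Reagents that add atoms: none
Why: Negishi coupling: zinc insertion into the primary iodide gives an alkylzinc iodide that tolerates the ketone and ester, and palladium-catalysed coupling with the alkenyl iodide proceeds with retention, forming C12–C13 and fixing the 13E geometry.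

**Step 18 (key step)**
Reactants: 30 ring A keto ester with complete side chain
Product: 32 3α,15,19-tris(TBS-oxy)-17-norlabd-13E-ene-6,8-dione (trans-fused; 5α-H; C9 side chain equatorial), via potassium dionate 31 (not isolated)
Conditions: KOt-Bu (2.5 equiv), t-BuOH/THF, high dilution, 0 °C to rt; then cold 0.5 M HCl
Reagents that add atoms: none
Why: Intramolecular Claisen condensation, the Dieckmann-type closure of a δ-keto ester to a cyclohexane-1,3-dione: KOt-Bu reversibly forms the C7 enolate of the C5 acetyl group, which adds to the C8 methyl ester, methoxide leaves, and deprotonation of the product at C7 between the two carbonyls makes the closure irreversible. Ring B closes in the 6-exo-trig mode onto the ester carbonyl, forming the C7–C8 bond. No stereocentre is set kinetically: C5 (α to the ketone) and C9 (α to the ester) can epimerise under the alkoxide before closure, and only the arrangement with C6 and C9 both equatorial on ring A closes easily, because the cis alternatives need C6 syn-axial to the 3α silyl ether or C9 syn-axial to the C18 methyl, so the trans-fused dione with the equatorial C9 side chain is expected. Chemoselectivity rests on the single ester in the substrate (C15 is a silyl ether) and on the fact that the C5 and C9 enolates could only close four-membered rings. Any 5- or 9-epimeric dione is not lost, since C9 becomes sp2 and C5 is re-equilibrated in step 21.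

**Step 19**
Reactants: 32 trans-fused 6,8-dione
Product: 33 3α,15,19-tris(TBS-oxy)-6-oxo-17-norlabda-7,13E-dien-8-yl triflate
Conditions: Tf2O, pyridine, CH2Cl2, −78 to −20 °C
Reagents that add atoms: triflic anhydride (O=S(=O)(OS(=O)(=O)C(F)(F)F)C(F)(F)F)
Why: O-sulfonylation of the enolised 1,3-dione should occur at the C8 oxygen, which neighbours only C9, and not at the C6 oxygen, which is peri to the C4 substituents and flanked by the C10 methyl.

**Step 20**
Reactants: 33 C8 enol triflate
Product: 34 3α,15,19-tris(TBS-oxy)labda-7,13E-dien-6-one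
Conditions: MeZnCl (2 M in THF), Pd(PPh3)4 (cat.), THF, 0 °C to rt
Reagents that add atoms: methylzinc chloride (C[Zn]Cl)
Why: Negishi coupling of the vinylogous acyl triflate installs the C17 methyl on C8; the organozinc does not add to the hindered C6 ketone.

**Step 21**
Reactants: 34 8-methyl-7-en-6-one
Product: 36 3α,15,19-tris(TBS-oxy)labda-8,13E-dien-6-one, via potassium dienolate 35 (not isolated)
Conditions: KOt-Bu (excess), t-BuOH/THF, degassed, rt; then poured into cold 10% aq. AcOH
Reagents that add atoms: none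
Why: Deconjugation by kinetic protonation: excess alkoxide forms the more substituted endocyclic dienolate by loss of H9 (preferred over the exocyclic one from C17), and rapid acid quench protonates it at C7 to give the C8=C9 ketone; C9 is erased and C5, α′ to the carbonyl, equilibrates to the trans fusion.

**Step 22**
Reactants: 36 labda-8,13E-dien-6-one
Product: 37 3α,15,19-tris(TBS-oxy)labda-8,13E-dien-6β-ol
Conditions: NaBH4, CeCl3·7H2O, MeOH/THF, −40 to −10 °C
Reagents that add atoms: none
Why: Luche-type borohydride reduction: the β face of C6 is shielded by the axial C10 methyl and the axial C4 CH2OTBS group, so hydride adds from the α face to give the axial 6β-alcohol, and the cold, cerium-buffered medium avoids reconjugation of the alkene.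

**Step 23**
Reactants: 37 tris-silyl 6β-alcohol
Product: 38 labda-8,13E-diene-3α,6β,15,19-tetraol
Conditions: TBAF, THF, rt to 50 °C
Reagents that add atoms: none
Why: Fluoride desilylation removes all three TBS ethers, with warming for the hindered axial 3α ether.

**Step 24**
Reactants: 38 tetraol
Product: 39 3α,6β,19-trihydroxylabda-8,13E-dien-15-al
Conditions: MnO2 (activated, excess), acetone/CH2Cl2, rt
Reagents that add atoms: none
Why: MnO2 oxidation is selective for the allylic C15 alcohol over the saturated secondary, homoallylic and neopentyl primary alcohols, and keeps the 13E geometry.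

**Step 25**
Reactants: 39 C15 enal
Product: 40 3α,6β,19-trihydroxylabda-8,13E-dien-15-oic acid (CNP0246116.2)
Conditions: NaClO2, NaH2PO4, 2-methyl-2-butene, t-BuOH/H2O, 0 °C to rt
Reagents that add atoms: sodium chlorite ([Na+].[O-]Cl=O)
Why: Pinnick oxidation converts the enal to the acid without touching the free alcohols, with the alkene scavenger protecting the tetrasubstituted C8=C9 bond from hypochlorite.

**Compound list**
1 | 2-methylcyclohexane-1,3-dione | CC1C(=O)CCCC1=O | starting material
2 | 2-(hydroxymethyl)-2-methylcyclohexane-1,3-dione | CC1(CO)C(=O)CCCC1=O | intermediate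
3 | 2-[(TBS-oxy)methyl]-2-methylcyclohexane-1,3-dione | CC1(CO[Si](C)(C)C(C)(C)C)C(=O)CCCC1=O | intermediate
4 | (2S,3R)-2-[(TBS-oxy)methyl]-3-hydroxy-2-methylcyclohexan-1-one | O=C1CCC[C@@H](O)[C@]1(C)CO[Si](C)(C)C(C)(C)C | intermediate
5 | (2S,3R)-3-(TBS-oxy)-2-[(TBS-oxy)methyl]-2-methylcyclohexan-1-one | O=C1CCC[C@@H](O[Si](C)(C)C(C)(C)C)[C@]1(C)CO[Si](C)(C)C(C)(C)C | intermediate
6 | lithium enolate of 5 (C5–OLi, C5=C10) | [Li]OC1=CCC[C@@H](O[Si](C)(C)C(C)(C)C)[C@]1(C)CO[Si](C)(C)C(C)(C)C | intermediate (not isolated)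
7 | (2S,3R)-3-(TBS-oxy)-2-[(TBS-oxy)methyl]-2,6-dimethylcyclohexan-1-one, both C6 epimers | CC1CC[C@@H](O[Si](C)(C)C(C)(C)C)[C@](C)(CO[Si](C)(C)C(C)(C)C)C1=O | intermediate
8 | potassium enolate of 7 | CC1=C(O[K])[C@@](C)(CO[Si](C)(C)C(C)(C)C)[C@H](O[Si](C)(C)C(C)(C)C)CC1 | intermediate (not isolated)
9 | (5R,6S)-5-(TBS-oxy)-6-[(TBS-oxy)methyl]-2,6-dimethylcyclohex-1-en-1-yl triflate | CC1=C(OS(=O)(=O)C(F)(F)F)[C@@](C)(CO[Si](C)(C)C(C)(C)C)[C@H](O[Si](C)(C)C(C)(C)C)CC1 | intermediate
10 | tributyl(1-ethoxyvinyl)stannane | CCCC[Sn](CCCC)(CCCC)C(=C)OCC | starting material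
11 | 1-ethoxyvinyl diene (enol ether of 12) | C=C(OCC)C1=C(C)CC[C@@H](O[Si](C)(C)C(C)(C)C)[C@]1(C)CO[Si](C)(C)C(C)(C)C | intermediate (not isolated)
12 | 1-[(5R,6S)-5-(TBS-oxy)-6-[(TBS-oxy)methyl]-2,6-dimethylcyclohex-1-en-1-yl]ethan-1-one | CC(=O)C1=C(C)CC[C@@H](O[Si](C)(C)C(C)(C)C)[C@]1(C)CO[Si](C)(C)C(C)(C)C | intermediate
13 | (1R)-1-[(5R,6S)-5-(TBS-oxy)-6-[(TBS-oxy)methyl]-2,6-dimethylcyclohex-1-en-1-yl]ethan-1-ol | C[C@@H](O)C1=C(C)CC[C@@H](O[Si](C)(C)C(C)(C)C)[C@]1(C)CO[Si](C)(C)C(C)(C)C | intermediate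
14 | 4-(benzyloxy)butanoic acid | OC(=O)CCCOCc1ccccc1 | starting material
15 | (1R)-allylic 4-(benzyloxy)butanoate of 13 | C[C@@H](OC(=O)CCCOCc1ccccc1)C1=C(C)CC[C@@H](O[Si](C)(C)C(C)(C)C)[C@]1(C)CO[Si](C)(C)C(C)(C)C | intermediate
16 | trimethylsilyl ketene acetal of 15 (either geometry) | C[C@@H](OC(O[Si](C)(C)C)=CCCOCc1ccccc1)C1=C(C)CC[C@@H](O[Si](C)(C)C(C)(C)C)[C@]1(C)CO[Si](C)(C)C(C)(C)C | intermediate (not isolated)
17 | trimethylsilyl ester of 18 | C/C=C1\[C@@](C)(CO[Si](C)(C)C(C)(C)C)[C@H](O[Si](C)(C)C(C)(C)C)CC[C@]1(C)C(CCOCc1ccccc1)C(=O)O[Si](C)(C)C | intermediate (not isolated)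
18 | ethylidene acid: ring A with (Z)-C5 ethylidene (methyl syn to C4), C10 β-methyl and α-CH(CO2H)CH2CH2OBn, 3α-OTBS, 19-OTBS; C9 epimers | C/C=C1\[C@@](C)(CO[Si](C)(C)C(C)(C)C)[C@H](O[Si](C)(C)C(C)(C)C)CC[C@]1(C)C(CCOCc1ccccc1)C(=O)O | intermediate
19 | methyl ester of 18 | C/C=C1\[C@@](C)(CO[Si](C)(C)C(C)(C)C)[C@H](O[Si](C)(C)C(C)(C)C)CC[C@]1(C)C(CCOCc1ccccc1)C(=O)OC | intermediate
20 | C6 alkylborane from 19 (drawn as the monoalkylborane) | CC(B)C1[C@@](C)(CO[Si](C)(C)C(C)(C)C)[C@H](O[Si](C)(C)C(C)(C)C)CC[C@]1(C)C(CCOCc1ccccc1)C(=O)OC | intermediate (not isolated)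
21 | C6 alcohol: ring A with C5–CH(OH)CH3; diastereomers at C5, C6, C9 | CC(O)C1[C@@](C)(CO[Si](C)(C)C(C)(C)C)[C@H](O[Si](C)(C)C(C)(C)C)CC[C@]1(C)C(CCOCc1ccccc1)C(=O)OC | intermediate
22 | methyl 12-(benzyloxy) keto ester: ring A with C5 acetyl, C10 carrying CH(CO2Me)CH2CH2OBn; C5 and C9 epimers | CC(=O)C1[C@@](C)(CO[Si](C)(C)C(C)(C)C)[C@H](O[Si](C)(C)C(C)(C)C)CC[C@]1(C)C(CCOCc1ccccc1)C(=O)OC | intermediate
23 | 12-hydroxy keto ester | CC(=O)C1[C@@](C)(CO[Si](C)(C)C(C)(C)C)[C@H](O[Si](C)(C)C(C)(C)C)CC[C@]1(C)C(CCO)C(=O)OC | intermediate (not isolated)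
24 | 12-iodo keto ester | CC(=O)C1[C@@](C)(CO[Si](C)(C)C(C)(C)C)[C@H](O[Si](C)(C)C(C)(C)C)CC[C@]1(C)C(CCI)C(=O)OC | intermediate
25 | but-2-yn-1-ol | CC#CCO | starting material
26 | tert-butyl(but-2-yn-1-yloxy)dimethylsilane | CC#CCO[Si](C)(C)C(C)(C)C | intermediate
27 | (E)-alkenylzirconocene chloride (cyclopentadienyl ligands drawn σ-bonded) | C/C(=C\CO[Si](C)(C)C(C)(C)C)[Zr](Cl)(C1C=CC=C1)C1C=CC=C1 | intermediate (not isolated)
28 | (E)-tert-butyl[(3-iodobut-2-en-1-yl)oxy]dimethylsilane | C/C(I)=C\CO[Si](C)(C)C(C)(C)C | intermediate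
29 | alkylzinc iodide from 24 | CC(=O)C1[C@@](C)(CO[Si](C)(C)C(C)(C)C)[C@H](O[Si](C)(C)C(C)(C)C)CC[C@]1(C)C(CC[Zn]I)C(=O)OC | intermediate (not isolated)
30 | methyl 3α,15,19-tris(TBS-oxy)-6-oxo-7,8-seco-17-norlabd-13E-en-8-oate (key-step precursor; C5 and C9 epimers) | CC(=O)C1[C@@](C)(CO[Si](C)(C)C(C)(C)C)[C@H](O[Si](C)(C)C(C)(C)C)CC[C@]1(C)C(CC/C(C)=C/CO[Si](C)(C)C(C)(C)C)C(=O)OC | intermediate
31 | potassium enolate of 32 (drawn as the 6-oxo-7-en-8-olate) | [K]OC=1[C@H](CC/C(C)=C/CO[Si](C)(C)C(C)(C)C)[C@@]2(C)CC[C@@H](O[Si](C)(C)C(C)(C)C)[C@](C)(CO[Si](C)(C)C(C)(C)C)[C@@H]2C(=O)C=1 | intermediate (not isolated)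
32 | 3α,15,19-tris(TBS-oxy)-17-norlabd-13E-ene-6,8-dione, trans-fused (5α-H), 9α-H | O=C1[C@H](CC/C(C)=C/CO[Si](C)(C)C(C)(C)C)[C@@]2(C)CC[C@@H](O[Si](C)(C)C(C)(C)C)[C@](C)(CO[Si](C)(C)C(C)(C)C)[C@@H]2C(=O)C1 | intermediate
33 | 3α,15,19-tris(TBS-oxy)-6-oxo-17-norlabda-7,13E-dien-8-yl triflate | FC(F)(F)S(=O)(=O)OC=1[C@H](CC/C(C)=C/CO[Si](C)(C)C(C)(C)C)[C@@]2(C)CC[C@@H](O[Si](C)(C)C(C)(C)C)[C@](C)(CO[Si](C)(C)C(C)(C)C)[C@@H]2C(=O)C=1 | intermediate
34 | 3α,15,19-tris(TBS-oxy)labda-7,13E-dien-6-one | CC=1[C@H](CC/C(C)=C/CO[Si](C)(C)C(C)(C)C)[C@@]2(C)CC[C@@H](O[Si](C)(C)C(C)(C)C)[C@](C)(CO[Si](C)(C)C(C)(C)C)[C@@H]2C(=O)C=1 | intermediate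
35 | potassium 6,8(9)-dienolate of 34 | CC1=C(CC/C(C)=C/CO[Si](C)(C)C(C)(C)C)[C@@]2(C)CC[C@@H](O[Si](C)(C)C(C)(C)C)[C@](C)(CO[Si](C)(C)C(C)(C)C)[C@@H]2C(O[K])=C1 | intermediate (not isolated)
36 | 3α,15,19-tris(TBS-oxy)labda-8,13E-dien-6-one | CC1=C(CC/C(C)=C/CO[Si](C)(C)C(C)(C)C)[C@@]2(C)CC[C@@H](O[Si](C)(C)C(C)(C)C)[C@](C)(CO[Si](C)(C)C(C)(C)C)[C@@H]2C(=O)C1 | intermediate
37 | 3α,15,19-tris(TBS-oxy)labda-8,13E-dien-6β-ol | CC1=C(CC/C(C)=C/CO[Si](C)(C)C(C)(C)C)[C@@]2(C)CC[C@@H](O[Si](C)(C)C(C)(C)C)[C@](C)(CO[Si](C)(C)C(C)(C)C)[C@@H]2[C@H](O)C1 | intermediate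
38 | labda-8,13E-diene-3α,6β,15,19-tetraol | CC1=C(CC/C(C)=C/CO)[C@@]2(C)CC[C@@H](O)[C@](C)(CO)[C@@H]2[C@H](O)C1 | intermediate
39 | 3α,6β,19-trihydroxylabda-8,13E-dien-15-al | CC1=C(CC/C(C)=C/C=O)[C@@]2(C)CC[C@@H](O)[C@](C)(CO)[C@@H]2[C@H](O)C1 | intermediate
40 | 3α,6β,19-trihydroxylabda-8,13E-dien-15-oic acid (CNP0246116.2) | CC1=C(CC/C(C)=C/C(=O)O)[C@@]2(C)CC[C@@H](O)[C@](C)(CO)[C@@H]2[C@H](O)C1 | target

**Step count**
Total: 25 steps. Longest linear sequence: 23 steps (steps 1–14 and 17–25 from 2-methylcyclohexane-1,3-dione); steps 15–16 are a two-step side branch.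

**Three steps most likely to fail**

Step 18 (ring B Claisen closure). The enolate addition to the neopentyl-like C8 ester may be slow, so that intermolecular condensation or slow base damage competes. Closure may also occur mainly from the C5 epimer that gives cis-fused material before C5 has equilibrated. Fallback: the reaction would set out from 30, whose methyl ester would be saponified (LiOH, THF/MeOH/H2O) to the keto acid F1. This would be converted with pentafluorophenol and a carbodiimide into the pentafluorophenyl ester F2. Ring B would then be closed by soft-enolisation C-acylation of the methyl ketone (MgBr2·OEt2, i-Pr2NEt, CH2Cl2, rt), which activates the acyl donor instead of relying on alkoxide. The route is rejoined at dione 32.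

Step 19 (regioselective triflation). Sulfonylation may take place at the C6 oxygen, or at both oxygens without discrimination, giving the regioisomeric enol triflate that would lead to a C6 methyl group. Fallback: the reaction would set out from 32 and use the opposite oxygen on purpose. O-methylation (Me2SO4, K2CO3, acetone) and separation would give the 6-methoxy-6-en-8-one vinylogous ester F3. 1,2-Addition of MeLi/CeCl3 (THF, −78 °C) to the C8 carbonyl would give the tertiary carbinol F4. Dilute aqueous HCl would then effect the Stork–Danheiser transposition (enol ether hydrolysis and dehydration) to the 8-methyl-7-en-6-one, rejoining the route at 34.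

Step 21 (deconjugation). The dienolate may be protonated at the γ-carbon and return the conjugated enone, the exocyclic dienolate from C17 may compete, or the β,γ-enone may reconjugate during work-up or before reduction. Fallback: the reaction would set out from 34, which would be converted into the thermodynamic dienyl acetate F5 (isopropenyl acetate, TsOH cat., 60 °C). Treatment of F5 with NaBH4 in EtOH/THF at 0 °C would cleave the acetate slowly, and the β,γ-enone released by α-protonation would be reduced as it forms, the classical dienol acetate route to homoallylic alcohols. The route is rejoined at the 6β-alcohol 37, bypassing isolated 36.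

**Further compounds**
F1 | step 18 | keto acid: 3α,15,19-tris(TBS-oxy)-6-oxo-7,8-seco-17-norlabd-13E-en-8-oic acid | CC(=O)C1[C@@](C)(CO[Si](C)(C)C(C)(C)C)[C@H](O[Si](C)(C)C(C)(C)C)CC[C@]1(C)C(CC/C(C)=C/CO[Si](C)(C)C(C)(C)C)C(=O)O
F2 | step 18 | pentafluorophenyl ester of F1 | CC(=O)C1[C@@](C)(CO[Si](C)(C)C(C)(C)C)[C@H](O[Si](C)(C)C(C)(C)C)CC[C@]1(C)C(CC/C(C)=C/CO[Si](C)(C)C(C)(C)C)C(=O)Oc1c(F)c(F)c(F)c(F)c1F
F3 | step 19 | 6-methoxy-3α,15,19-tris(TBS-oxy)-17-norlabda-6,13E-dien-8-one | O=C1[C@H](CC/C(C)=C/CO[Si](C)(C)C(C)(C)C)[C@@]2(C)CC[C@@H](O[Si](C)(C)C(C)(C)C)[C@](C)(CO[Si](C)(C)C(C)(C)C)[C@@H]2C(OC)=C1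
F4 | step 19 | 6-methoxy-3α,15,19-tris(TBS-oxy)labda-6,13E-dien-8-ol (C8 epimers) | CC1(O)[C@H](CC/C(C)=C/CO[Si](C)(C)C(C)(C)C)[C@@]2(C)CC[C@@H](O[Si](C)(C)C(C)(C)C)[C@](C)(CO[Si](C)(C)C(C)(C)C)[C@@H]2C(OC)=C1
F5 | step 21 | 3α,15,19-tris(TBS-oxy)labda-6,8,13E-trien-6-yl acetate | CC1=C(CC/C(C)=C/CO[Si](C)(C)C(C)(C)C)[C@@]2(C)CC[C@@H](O[Si](C)(C)C(C)(C)C)[C@](C)(CO[Si](C)(C)C(C)(C)C)[C@@H]2C(OC(C)=O)=C1
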